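**Retrosynthetic overview**
- The angelate goes on last: Yamaguchi esterification of O3 of a 2,18-bis-silylated decalin-3-ol, then desilylation.
- Rings A and B come from one Lewis-acid epoxy-polyene bicyclisation of an acyclic precursor. Ring A closes first (C4–C5), ring B second (C9–C10), and a Z allylsilane terminator leaves the C8 exo-methylene. The butenolide ring is made before either and carried through.
- The acyclic precursor comes from a late sp3–sp2 Negishi coupling at C5–C6 of fragment A (C1–C5, C10, C18–C20) and fragment B (C6–C9, C11–C17).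
- Fragment A: propargyl alcohol, DMF and propargyl bromide; two Negishi carboaluminations, a catalytic asymmetric propargylation (C2) and a hydroxyl-directed epoxidation (C3, C4).
- Fragment B: 3-butyn-1-ol, ethylene oxide and tetronic acid; silylmethyl carbocupration, then Negishi coupling with 4-bromofuran-2(5H)-one.

Assumption: positions use labdane numbering (C1–C20); the SMILES is read as the (2S,3S,4S,5S,9R,10S) isomer (trans-decalin; 2-OH, 3-O-acyl and 4-CH2OH equatorial; 4-CH3 axial) with a Z (angelate) ester.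

**Route**

Step 1
Reactants: 1 propargyl alcohol
Product: 3 (2E)-3-iodo-2-methylprop-2-en-1-ol, via alkenylalane 2 (not isolated)
Conditions: Me3Al (2.5 equiv), Cp2ZrCl2 (0.25 equiv), CH2Cl2, 0 °C to rt; then I2, THF, −30 to 0 °C
Reagents that add atoms: trimethylaluminium (C[Al](C)C); iodine (II)
Why: Negishi zirconium-catalysed carboalumination adds Me–Al syn across the alkyne with aluminium on the terminal carbon, and iodinolysis with retention gives the E iodide.

Step 2
Reactants: 3 (2E)-3-iodo-2-methylprop-2-en-1-ol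
Product: 4 tert-butyl{[(2E)-3-iodo-2-methylprop-2-en-1-yl]oxy}dimethylsilane
Conditions: TBSCl, imidazole, CH2Cl2, 0 °C to rt
Reagents that add atoms: tert-butyldimethylsilyl chloride (CC(C)(C)[Si](C)(C)Cl)
Why: Silyl protection of the primary alcohol so that the vinyl iodide can be lithiated.

Step 3
Reactants: 4 silylated iodoalkene
Product: 6 (2E)-4-[(tert-butyldimethylsilyl)oxy]-3-methylbut-2-enal, via vinyllithium 5 (not isolated)
Conditions: t-BuLi (2.1 equiv), Et2O, −78 °C; then DMF, −78 to 0 °C; aq. NH4Cl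
Reagents that add atoms: N,N-dimethylformamide (CN(C)C=O)
Why: Lithium–iodine exchange proceeds with retention of alkene geometry and formylation of the vinyllithium with DMF gives the E enal (C2 as the aldehyde carbon).

Step 4
Reactants: 7 propargyl bromide
Product: 9 4,4,5,5-tetramethyl-2-(propa-1,2-dien-1-yl)-1,3,2-dioxaborolane, via allenylmagnesium bromide 8 (not isolated)
Conditions: Mg, HgCl2 (1 mol%), Et2O, 0 °C; then i-PrOBpin, −78 °C to rt; aq. NH4Cl
Reagents that add atoms: 2-isopropoxy-4,4,5,5-tetramethyl-1,3,2-dioxaborolane (CC(C)OB1OC(C)(C)C(C)(C)O1)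
Why: Grignard formation gives the allenyl magnesium species, which is borylated to the allenylboronate used as the propargyl donor.

Step 5
Reactants: 6 E enal; 9 allenylboronate
Product: 10 (2E,4S)-1-[(tert-butyldimethylsilyl)oxy]-2-methylhept-2-en-6-yn-4-ol
Conditions: (S)-TRIP phosphoric acid [(S)-3,3′-bis(2,4,6-triisopropylphenyl)-1,1′-binaphthyl-2,2′-diyl hydrogen phosphate] (5 mol%), 4 Å MS, toluene, −20 °C, 48 h
Reagents that add atoms: none
Why: Chiral Brønsted acid-catalysed allenylboration (SE2′ propargylation through a closed six-membered transition state in which the acid blocks one aldehyde face) sets C2 as S; the sense is assigned by analogy with aryl and alkenyl aldehydes and the antipodal acid would give the 4R alcohol.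

Step 6
Reactants: 10 homopropargylic alcohol
Product: 12 (2E,4S,6E)-1-[(tert-butyldimethylsilyl)oxy]-7-iodo-2,6-dimethylhepta-2,6-dien-4-ol, via alkenylalane 11 (not isolated)
Conditions: Me3Al (4 equiv), Cp2ZrCl2 (0.3 equiv), H2O (1 equiv), CH2Cl2, −20 to 0 °C; then I2, THF, −30 to 0 °C; aq. Rochelle salt
Reagents that add atoms: trimethylaluminium (C[Al](C)C); iodine (II)
Why: Water-accelerated Negishi carboalumination of the terminal alkyne (the alcohol is carried as its aluminium alkoxide) followed by iodinolysis fixes the E trisubstituted vinyl iodide that becomes C5=C10 with the C20 methyl.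

Step 7
Reactants: 12 dienyl iodide alcohol
Product: 13 (1S,3E)-1-[(2R,3R)-3-{[(tert-butyldimethylsilyl)oxy]methyl}-3-methyloxiran-2-yl]-4-iodo-3-methylbut-3-en-1-ol
Conditions: mCPBA (1.1 equiv), NaHCO3, CH2Cl2, −20 to 0 °C
Reagents that add atoms: 3-chloroperoxybenzoic acid (OOC(=O)c1cccc(Cl)c1)
Why: Hydroxyl-directed (Henbest) peracid epoxidation in which A(1,3) strain from the cis methyl holds the carbinol H in the alkene plane, so oxygen is delivered syn to the hydroxyl and gives the threo epoxy alcohol (C3 R, C4 R; about 10–20:1 expected); the electron-poor iodoalkene does not react.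

Step 8
Reactants: 13 epoxy alcohol
Product: 14 tert-butyl{[(1S,3E)-1-[(2R,3R)-3-{[(tert-butyldimethylsilyl)oxy]methyl}-3-methyloxiran-2-yl]-4-iodo-3-methylbut-3-en-1-yl]oxy}dimethylsilane (fragment A)
Conditions: TBSCl, imidazole, DMAP (cat.), DMF, rt to 40 °C
Reagents that add atoms: tert-butyldimethylsilyl chloride (CC(C)(C)[Si](C)(C)Cl)
Why: Silylation of the secondary alcohol under non-acidic conditions leaves the epoxide and vinyl iodide intact.

Step 9
Reactants: 15 3-butyn-1-ol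
Product: 16 (but-3-yn-1-yloxy)(tert-butyl)dimethylsilane
Conditions: TBSCl, imidazole, CH2Cl2, rt
Reagents that add atoms: tert-butyldimethylsilyl chloride (CC(C)(C)[Si](C)(C)Cl)
Why: Silyl protection of the future C6 oxygen with a bulky, poorly coordinating group.

Step 10
Reactants: 16 silylated butynol; 17 ethylene oxide
Product: 19 (3Z)-6-[(tert-butyldimethylsilyl)oxy]-4-[(trimethylsilyl)methyl]hex-3-en-1-ol, via alkenylcopper 18 (not isolated)
Conditions: Me3SiCH2MgCl (1.2 equiv), CuBr·SMe2 (1.2 equiv), Et2O/Me2S, −40 °C; add 16, −25 °C, 24 h; then 1-pentynyllithium, THF, ethylene oxide (3 equiv), −40 to 0 °C; aq. NH4Cl/NH3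
Reagents that add atoms: (trimethylsilyl)methylmagnesium chloride (C[Si](C)(C)C[Mg]Cl)
Why: Normant syn-carbocupration puts the silylmethyl group on the internal carbon and copper on the terminal carbon, and the alkenylcopper (as its mixed alkynyl cuprate) opens ethylene oxide with retention, which fixes the Z allylsilane (C17 cis to C11).

Step 11
Reactants: 19 homoallylic alcohol
Product: 20 {[(3Z)-6-bromo-3-[(trimethylsilyl)methyl]hex-3-en-1-yl]oxy}(tert-butyl)dimethylsilane
Conditions: CBr4, PPh3, CH2Cl2, 0 °C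
Reagents that add atoms: carbon tetrabromide (BrC(Br)(Br)Br)
Why: Appel bromination is neutral and free of electrophilic halogen, so the allylsilane and silyl ether survive.

Step 12
Reactants: 21 tetronic acid
Product: 22 4-bromofuran-2(5H)-one
Conditions: (COBr)2, DMF (cat.), CH2Cl2, 0 °C to rt
Reagents that add atoms: oxalyl bromide (O=C(Br)C(=O)Br)
Why: Vilsmeier-type deoxybromination of the vinylogous acid gives the β-bromo butenolide.

Step 13
Reactants: 20 bromide; 22 4-bromofuran-2(5H)-one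
Product: 24 4-[(3Z)-6-[(tert-butyldimethylsilyl)oxy]-4-[(trimethylsilyl)methyl]hex-3-en-1-yl]furan-2(5H)-one, via alkylzinc bromide 23 (not isolated)
Conditions: Zn dust, LiCl, THF, 50 °C; then 22, Pd(OAc)2 (2 mol%), SPhos (4 mol%), THF, rt
Reagents that add atoms: none
Why: Zinc insertion into the primary bromide and Negishi sp3–sp2 cross-coupling with the activated vinyl bromide forms C12–C13 and installs the butenolide.

Step 14
Reactants: 24 silylated butenolide
Product: 25 4-[(3Z)-6-hydroxy-4-[(trimethylsilyl)methyl]hex-3-en-1-yl]furan-2(5H)-one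
Conditions: PPTS (0.2 equiv), MeOH, 40 °C
Reagents that add atoms: none
Why: Mild acid methanolysis removes the primary TBS ether without protodesilylating the allylsilane or touching the lactone.

Step 15
Reactants: 25 alcohol
Product: 26 4-[(3Z)-6-bromo-4-[(trimethylsilyl)methyl]hex-3-en-1-yl]furan-2(5H)-one (fragment B)
Conditions: CBr4, PPh3, CH2Cl2, 0 °C
Reagents that add atoms: carbon tetrabromide (BrC(Br)(Br)Br)
Why: Appel bromination of the primary alcohol under neutral conditions.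

Step 16
Reactants: 26 fragment B bromide; 14 fragment A vinyl iodide
Product: 28 4-[(3Z,7E,10S)-10-[(tert-butyldimethylsilyl)oxy]-10-[(2R,3R)-3-{[(tert-butyldimethylsilyl)oxy]methyl}-3-methyloxiran-2-yl]-8-methyl-4-[(trimethylsilyl)methyl]deca-3,7-dien-1-yl]furan-2(5H)-one, via alkylzinc bromide 27 (not isolated)
Conditions: Zn dust, LiCl, THF, 50 °C; then 14, PdCl2(dppf) (5 mol%), THF, rt to 40 °C
Reagents that add atoms: none
Why: Negishi coupling of the homoallylic alkylzinc with the E vinyl iodide forms C5–C6 with retention of alkene geometry, and the organozinc tolerates the epoxide, silyl ethers, allylsilane and lactone.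

Step 17
Reactants: 28 epoxy-diene allylsilane
Product: 29 4-{2-[(1R,4aS,5S,6S,7S,8aS)-7-[(tert-butyldimethylsilyl)oxy]-5-{[(tert-butyldimethylsilyl)oxy]methyl}-6-hydroxy-5,8a-dimethyl-2-methylidenedecahydronaphthalen-1-yl]ethyl}furan-2(5H)-one
Conditions: MeAlCl2 (3 equiv), CH2Cl2, −78 °C, 1 h; Et3N/MeOH quench, aq. Rochelle salt
Reagents that add atoms: none
Why: Lewis-acid epoxy-polyene (cation–olefin) bicyclisation through a chair–chair transition state: anti opening of the epoxide at C4 with inversion, the E C5=C10 alkene giving the trans ring fusion (C5, C10), the Z allylsilane giving the equatorial C9 side chain and, by loss of silicon, only the C8 exo-methylene, with the C2 and C4 oxygen substituents equatorial.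

Step 18
Reactants: 29 decalin-3-ol; 30 angelic acid [(2Z)-2-methylbut-2-enoic acid]
Product: 32 (1S,2S,3S,4aS,5R,8aS)-3-[(tert-butyldimethylsilyl)oxy]-1-{[(tert-butyldimethylsilyl)oxy]methyl}-1,4a-dimethyl-6-methylidene-5-[2-(5-oxo-2,5-dihydrofuran-3-yl)ethyl]decahydronaphthalen-2-yl (2Z)-2-methylbut-2-enoate, via mixed anhydride 31 (not isolated)
Conditions: 30, 2,4,6-trichlorobenzoyl chloride, Et3N, toluene, rt, 2 h; then 29, toluene, 80 °C
Reagents that add atoms: none
Why: Yamaguchi esterification through the mixed anhydride without a nucleophilic catalyst acylates the equatorial C3 hydroxyl while avoiding the conjugate-addition pathway that isomerises angelate to tiglate.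

Step 19
Reactants: 32 bis-silylated angelate
Product: 33 [(1S,2S,3S,4aS,5R,8aS)-3-hydroxy-1-(hydroxymethyl)-1,4a-dimethyl-6-methylidene-5-[2-(5-oxo-2,5-dihydrofuran-3-yl)ethyl]decahydronaphthalen-2-yl] (2Z)-2-methylbut-2-enoate (target)
Conditions: HF·pyridine, pyridine, THF, 0 °C to rt
Reagents that add atoms: none
Why: Buffered fluoride desilylation removes both TBS ethers under mildly acidic conditions, where acyl migration and alkene isomerisation are slow.

**Compound list**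

1 | propargyl alcohol | C#CCO | starting material
2 | dimethyl[(1E)-3-[(dimethylalumanyl)oxy]-2-methylprop-1-en-1-yl]alumane | C[Al](C)/C=C(\C)CO[Al](C)C | intermediate
3 | (2E)-3-iodo-2-methylprop-2-en-1-ol | OC/C(C)=C/I | intermediate
4 | tert-butyl{[(2E)-3-iodo-2-methylprop-2-en-1-yl]oxy}dimethylsilane | CC(C)(C)[Si](C)(C)OC/C(C)=C/I | intermediate
5 | [(1E)-3-[(tert-butyldimethylsilyl)oxy]-2-methylprop-1-en-1-yl]lithium | CC(C)(C)[Si](C)(C)OC/C(C)=C/[Li] | intermediate
6 | (2E)-4-[(tert-butyldimethylsilyl)oxy]-3-methylbut-2-enal | CC(C)(C)[Si](C)(C)OC/C(C)=C/C=O | intermediate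
7 | propargyl bromide | C#CCBr | starting material
8 | propa-1,2-dien-1-ylmagnesium bromide | C=C=C[Mg]Br | intermediate
9 | 4,4,5,5-tetramethyl-2-(propa-1,2-dien-1-yl)-1,3,2-dioxaborolane | C=C=CB1OC(C)(C)C(C)(C)O1 | intermediate
10 | (2E,4S)-1-[(tert-butyldimethylsilyl)oxy]-2-methylhept-2-en-6-yn-4-ol | C#CC[C@H](O)/C=C(\C)CO[Si](C)(C)C(C)(C)C | intermediate
11 | [(1E,4S,5E)-7-[(tert-butyldimethylsilyl)oxy]-4-[(dimethylalumanyl)oxy]-2,6-dimethylhepta-1,5-dien-1-yl]dimethylalumane | C[Al](C)/C=C(\C)C[C@H](O[Al](C)C)/C=C(\C)CO[Si](C)(C)C(C)(C)C | intermediate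
12 | (2E,4S,6E)-1-[(tert-butyldimethylsilyl)oxy]-7-iodo-2,6-dimethylhepta-2,6-dien-4-ol | I/C=C(\C)C[C@H](O)/C=C(\C)CO[Si](C)(C)C(C)(C)C | intermediate
13 | (1S,3E)-1-[(2R,3R)-3-{[(tert-butyldimethylsilyl)oxy]methyl}-3-methyloxiran-2-yl]-4-iodo-3-methylbut-3-en-1-ol | I/C=C(\C)C[C@H](O)[C@@H](O1)[C@@]1(C)CO[Si](C)(C)C(C)(C)C | intermediate
14 | tert-butyl{[(1S,3E)-1-[(2R,3R)-3-{[(tert-butyldimethylsilyl)oxy]methyl}-3-methyloxiran-2-yl]-4-iodo-3-methylbut-3-en-1-yl]oxy}dimethylsilane | I/C=C(\C)C[C@H](O[Si](C)(C)C(C)(C)C)[C@@H](O1)[C@@]1(C)CO[Si](C)(C)C(C)(C)C | intermediate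
15 | 3-butyn-1-ol | C#CCCO | starting material
16 | (but-3-yn-1-yloxy)(tert-butyl)dimethylsilane | C#CCCO[Si](C)(C)C(C)(C)C | intermediate
17 | ethylene oxide | C1CO1 | starting material
18 | [(1Z)-4-[(tert-butyldimethylsilyl)oxy]-2-[(trimethylsilyl)methyl]but-1-en-1-yl]copper | C[Si](C)(C)C/C(CCO[Si](C)(C)C(C)(C)C)=C\[Cu] | intermediate
19 | (3Z)-6-[(tert-butyldimethylsilyl)oxy]-4-[(trimethylsilyl)methyl]hex-3-en-1-ol | OCC/C=C(\C[Si](C)(C)C)CCO[Si](C)(C)C(C)(C)C | intermediate
20 | {[(3Z)-6-bromo-3-[(trimethylsilyl)methyl]hex-3-en-1-yl]oxy}(tert-butyl)dimethylsilane | BrCC/C=C(\C[Si](C)(C)C)CCO[Si](C)(C)C(C)(C)C | intermediate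
21 | tetronic acid (4-hydroxyfuran-2(5H)-one) | OC1=CC(=O)OC1 | starting material
22 | 4-bromofuran-2(5H)-one | BrC1=CC(=O)OC1 | intermediate
23 | bromo[(3Z)-6-[(tert-butyldimethylsilyl)oxy]-4-[(trimethylsilyl)methyl]hex-3-en-1-yl]zinc | Br[Zn]CC/C=C(\C[Si](C)(C)C)CCO[Si](C)(C)C(C)(C)C | intermediate
24 | 4-[(3Z)-6-[(tert-butyldimethylsilyl)oxy]-4-[(trimethylsilyl)methyl]hex-3-en-1-yl]furan-2(5H)-one | CC(C)(C)[Si](C)(C)OCC/C(C[Si](C)(C)C)=C/CCC1=CC(=O)OC1 | intermediate
25 | 4-[(3Z)-6-hydroxy-4-[(trimethylsilyl)methyl]hex-3-en-1-yl]furan-2(5H)-one | OCC/C(C[Si](C)(C)C)=C/CCC1=CC(=O)OC1 | intermediate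
26 | 4-[(3Z)-6-bromo-4-[(trimethylsilyl)methyl]hex-3-en-1-yl]furan-2(5H)-one | BrCC/C(C[Si](C)(C)C)=C/CCC1=CC(=O)OC1 | intermediate
27 | bromo[(3Z)-6-(5-oxo-2,5-dihydrofuran-3-yl)-3-[(trimethylsilyl)methyl]hex-3-en-1-yl]zinc | Br[Zn]CC/C(C[Si](C)(C)C)=C/CCC1=CC(=O)OC1 | intermediate
28 | 4-[(3Z,7E,10S)-10-[(tert-butyldimethylsilyl)oxy]-10-[(2R,3R)-3-{[(tert-butyldimethylsilyl)oxy]methyl}-3-methyloxiran-2-yl]-8-methyl-4-[(trimethylsilyl)methyl]deca-3,7-dien-1-yl]furan-2(5H)-one | C[Si](C)(C)C/C(=C\CCC1=CC(=O)OC1)CC/C=C(\C)C[C@H](O[Si](C)(C)C(C)(C)C)[C@@H](O2)[C@@]2(C)CO[Si](C)(C)C(C)(C)C | intermediate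
29 | 4-{2-[(1R,4aS,5S,6S,7S,8aS)-7-[(tert-butyldimethylsilyl)oxy]-5-{[(tert-butyldimethylsilyl)oxy]methyl}-6-hydroxy-5,8a-dimethyl-2-methylidenedecahydronaphthalen-1-yl]ethyl}furan-2(5H)-one | C=C1CC[C@H]2[C@@](C)(C[C@H](O[Si](C)(C)C(C)(C)C)[C@@H](O)[C@]2(C)CO[Si](C)(C)C(C)(C)C)[C@@H]1CCC1=CC(=O)OC1 | intermediate
30 | angelic acid [(2Z)-2-methylbut-2-enoic acid] | C/C=C(/C)C(=O)O | starting material
31 | (2Z)-2-methylbut-2-enoic 2,4,6-trichlorobenzoic anhydride | C/C=C(/C)C(=O)OC(=O)c1c(Cl)cc(Cl)cc1Cl | intermediate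
32 | (1S,2S,3S,4aS,5R,8aS)-3-[(tert-butyldimethylsilyl)oxy]-1-{[(tert-butyldimethylsilyl)oxy]methyl}-1,4a-dimethyl-6-methylidene-5-[2-(5-oxo-2,5-dihydrofuran-3-yl)ethyl]decahydronaphthalen-2-yl (2Z)-2-methylbut-2-enoate | C=C1CC[C@H]2[C@@](C)(C[C@H](O[Si](C)(C)C(C)(C)C)[C@@H](OC(=O)/C(C)=C\C)[C@]2(C)CO[Si](C)(C)C(C)(C)C)[C@@H]1CCC1=CC(=O)OC1 | intermediate
33 | [(1S,2S,3S,4aS,5R,8aS)-3-hydroxy-1-(hydroxymethyl)-1,4a-dimethyl-6-methylidene-5-[2-(5-oxo-2,5-dihydrofuran-3-yl)ethyl]decahydronaphthalen-2-yl] (2Z)-2-methylbut-2-enoate | C=C1CC[C@H]2[C@@](C)(C[C@H](O)[C@@H](OC(=O)/C(C)=C\C)[C@]2(C)CO)[C@@H]1CCC1=CC(=O)OC1 | target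

**Step count**

Total: 19 steps.
Longest linear sequence: 11 steps (1, 2, 3, 5, 6, 7, 8, 16, 17, 18, 19). The fragment B line (9, 10, 11, 13, 14, 15, then 16–19) is 10 steps; steps 4 and 12 are one-step side branches.

**Steps most likely to fail, with fallbacks**

Step 17 (bicyclisation of 28). The epoxide carries two neighbouring silyloxy groups that slow ionisation at C4, and the lactone binds the Lewis acid, so hydride shift to a C3 ketone or incomplete cyclisation may compete. The fallback cyclises a lactone-free substrate and attaches the butenolide afterwards; it sets out from 19 and comes back at 29. Acetylation of 19 (Ac2O, pyridine) gives (3Z)-6-[(tert-butyldimethylsilyl)oxy]-4-[(trimethylsilyl)methyl]hex-3-en-1-yl acetate F1. PPTS in MeOH gives (3Z)-6-hydroxy-4-[(trimethylsilyl)methyl]hex-3-en-1-yl acetate F2, and CBr4/PPh3 gives (3Z)-6-bromo-4-[(trimethylsilyl)methyl]hex-3-en-1-yl acetate F3. Zinc dust and LiCl give the alkylzinc bromide F4, which is coupled with 14 (PdCl2(dppf)) to the acetoxy epoxy-diene allylsilane F5. MeAlCl2 at −78 °C closes rings A and B to the acetoxyethyl decalinol F6, and K2CO3 in MeOH gives the diol F7. CBr4/PPh3 at 0 °C converts only the primary alcohol into the bromide F8. A nickel-catalysed reductive cross-electrophile coupling of F8 with 22 (NiBr2·glyme, 4,4′-di-tert-butyl-2,2′-bipyridine, Zn, NaI, DMA) then gives 29.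

Step 10 (silylmethyl carbocupration). (Trimethylsilyl)methylcopper transfers its group sluggishly and the alkenylcopper is a weak nucleophile toward epoxides. The fallback builds the alkene by a ring-enforced trans-hydrosilylation and puts the silylmethyl group on by cross-coupling; it sets out from 16 and comes back at 19. n-BuLi converts 16 into the lithium acetylide F9, which opens ethylene oxide 17 (BF3·OEt2, THF, −78 °C) to 6-[(tert-butyldimethylsilyl)oxy]hex-3-yn-1-ol F10. (Me2HSi)2NH gives the dimethylsilyl ether F11, and [Cp*Ru(MeCN)3]PF6 (2 mol%, CH2Cl2) closes it by intramolecular trans-hydrosilylation to 3-{2-[(tert-butyldimethylsilyl)oxy]ethyl}-2,2-dimethyl-5,6-dihydro-2H-1,2-oxasiline F12, in which the ring holds silicon cis to the oxyethyl arm. N-Iodosuccinimide in hexafluoroisopropanol (0 °C, then aqueous K2CO3) replaces silicon by iodine with retention and gives (3Z)-6-[(tert-butyldimethylsilyl)oxy]-4-iodohex-3-en-1-ol F13. Kumada coupling of F13 with Me3SiCH2MgCl (3 equiv, Pd(PPh3)4, THF, 50 °C) gives 19.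

Step 18 (angeloylation of the hindered C3 hydroxyl). Acylation may be slow next to the C2 silyl ether and the quaternary C4, and forcing it risks leakage to the E (tiglate) ester. The fallback builds the Z alkene on the ester; it sets out from 29 and comes back at 32. Esterification of 29 with 2-[bis(2-methylphenoxy)phosphoryl]propanoic acid (DCC, DMAP cat., CH2Cl2) gives the C3 2-[bis(2-methylphenoxy)phosphoryl]propanoate F14. An Ando-type Z-selective Horner–Wadsworth–Emmons reaction of F14 with acetaldehyde (NaI, DBU, THF, −78 to 0 °C) gives 32.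

**Further compounds**

F1 | step 17 | (3Z)-6-[(tert-butyldimethylsilyl)oxy]-4-[(trimethylsilyl)methyl]hex-3-en-1-yl acetate | CC(=O)OCC/C=C(\C[Si](C)(C)C)CCO[Si](C)(C)C(C)(C)C
F2 | step 17 | (3Z)-6-hydroxy-4-[(trimethylsilyl)methyl]hex-3-en-1-yl acetate | CC(=O)OCC/C=C(\C[Si](C)(C)C)CCO
F3 | step 17 | (3Z)-6-bromo-4-[(trimethylsilyl)methyl]hex-3-en-1-yl acetate | CC(=O)OCC/C=C(\C[Si](C)(C)C)CCBr
F4 | step 17 | [(3Z)-6-acetoxy-3-[(trimethylsilyl)methyl]hex-3-en-1-yl](bromo)zinc | CC(=O)OCC/C=C(\C[Si](C)(C)C)CC[Zn]Br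
F5 | step 17 | (3Z,7E,10S)-10-[(tert-butyldimethylsilyl)oxy]-10-[(2R,3R)-3-{[(tert-butyldimethylsilyl)oxy]methyl}-3-methyloxiran-2-yl]-8-methyl-4-[(trimethylsilyl)methyl]deca-3,7-dien-1-yl acetate | CC(=O)OCC/C=C(\C[Si](C)(C)C)CC/C=C(\C)C[C@H](O[Si](C)(C)C(C)(C)C)[C@@H](O1)[C@@]1(C)CO[Si](C)(C)C(C)(C)C
F6 | step 17 | 2-[(1R,4aS,5S,6S,7S,8aS)-7-[(tert-butyldimethylsilyl)oxy]-5-{[(tert-butyldimethylsilyl)oxy]methyl}-6-hydroxy-5,8a-dimethyl-2-methylidenedecahydronaphthalen-1-yl]ethyl acetate | C=C1CC[C@H]2[C@@](C)(C[C@H](O[Si](C)(C)C(C)(C)C)[C@@H](O)[C@]2(C)CO[Si](C)(C)C(C)(C)C)[C@@H]1CCOC(C)=O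
F7 | step 17 | 2-[(1R,4aS,5S,6S,7S,8aS)-7-[(tert-butyldimethylsilyl)oxy]-5-{[(tert-butyldimethylsilyl)oxy]methyl}-6-hydroxy-5,8a-dimethyl-2-methylidenedecahydronaphthalen-1-yl]ethan-1-ol | C=C1CC[C@H]2[C@@](C)(C[C@H](O[Si](C)(C)C(C)(C)C)[C@@H](O)[C@]2(C)CO[Si](C)(C)C(C)(C)C)[C@@H]1CCO
F8 | step 17 | (1S,2S,3S,4aS,5R,8aS)-5-(2-bromoethyl)-3-[(tert-butyldimethylsilyl)oxy]-1-{[(tert-butyldimethylsilyl)oxy]methyl}-1,4a-dimethyl-6-methylidenedecahydronaphthalen-2-ol | C=C1CC[C@H]2[C@@](C)(C[C@H](O[Si](C)(C)C(C)(C)C)[C@@H](O)[C@]2(C)CO[Si](C)(C)C(C)(C)C)[C@@H]1CCBr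
F9 | step 10 | {4-[(tert-butyldimethylsilyl)oxy]but-1-yn-1-yl}lithium | [Li]C#CCCO[Si](C)(C)C(C)(C)C
F10 | step 10 | 6-[(tert-butyldimethylsilyl)oxy]hex-3-yn-1-ol | OCCC#CCCO[Si](C)(C)C(C)(C)C
F11 | step 10 | tert-butyl({6-[(dimethylsilyl)oxy]hex-3-yn-1-yl}oxy)dimethylsilane | C[SiH](C)OCCC#CCCO[Si](C)(C)C(C)(C)C
F12 | step 10 | 3-{2-[(tert-butyldimethylsilyl)oxy]ethyl}-2,2-dimethyl-5,6-dihydro-2H-1,2-oxasiline | C[Si]1(C)OCCC=C1CCO[Si](C)(C)C(C)(C)C
F13 | step 10 | (3Z)-6-[(tert-butyldimethylsilyl)oxy]-4-iodohex-3-en-1-ol | OCC/C=C(\I)CCO[Si](C)(C)C(C)(C)C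
F14 | step 18 | (1S,2S,3S,4aS,5R,8aS)-3-[(tert-butyldimethylsilyl)oxy]-1-{[(tert-butyldimethylsilyl)oxy]methyl}-1,4a-dimethyl-6-methylidene-5-[2-(5-oxo-2,5-dihydrofuran-3-yl)ethyl]decahydronaphthalen-2-yl 2-[bis(2-methylphenoxy)phosphoryl]propanoate (both epimers at the phosphonate carbon) | C=C1CC[C@H]2[C@@](C)(C[C@H](O[Si](C)(C)C(C)(C)C)[C@@H](OC(=O)C(C)P(=O)(Oc3ccccc3C)Oc3ccccc3C)[C@]2(C)CO[Si](C)(C)C(C)(C)C)[C@@H]1CCC1=CC(=O)OC1
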